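**Plan**

- Numbering and faces: ring carbons C1 (carbinol), C5 (acyloxy), C6 (lactone O), C7, C8 (CH2), C9 (CHOH), C10 (CHMe); lactone C11(=C13)/C12; side chain C2(=O)–C3=C4–C15. β is the face of 9-OH, α the face of 10-CH3.
- Retrosynthesis: the C5 ester, the C11=C13 methylene and the C1–C2 bond (acyl group masked as an allenyl ether, added to a C1 ketone) are cut first. The C6–O lactone bond and C5–OH go back to a 5β,6β-epoxide of a C1-keto-C5=C6 enone. C7–C8 and C9–C10 are then cut together as a [5+2] cycloaddition of a vinylcyclopropane (alkene C7=C6, ring C5/C1/C10) with a borylalkyne (C8≡C9).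
- Enabling feature: in the cycloheptane ring, C8–C9 is a two-carbon unit flanked by C7 and C10. The other five ring carbons carry oxygen at C1, C5 and C6. The C5/C6 dioxygen pair is a masked C5=C6 alkene (the alkene a vinylcyclopropane cycloaddition leaves behind), the C1 oxygen can ride on the cyclopropane, and the C9 oxygen can start as boron on the alkyne.
- Forward order: enol ether → cyclopropane (C5, C1, C10) → Z-alkenylcyclopropane → seven-membered ring (step 6) → C9 alcohol, C1 ketone, epoxide, γ-lactone → C1 side chain → methylene, ester, unmasking.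
- Stereochemistry: absolute configuration from the catalytic asymmetric cyclopropanation (C10 and the relay centre C1) and from (S)-2-methylbutanoic acid. C7 comes from the stereospecific cycloaddition, C9 from a 1,3-syn reduction directed by C1–OH, C5/C6 from β-epoxidation anti to the C7 chain with inversion at C6, and C1 from chelation-controlled addition anti to the C10 methyl.

Key step: step 6

Assumption: 1-methoxybut-2-yne is taken as a catalogue compound; otherwise one O-methylation of but-2-yn-1-ol precedes step 14.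

**Route**

Step 1
Reactants: 1 allyl tert-butyldimethylsilyl ether
Product: 2 (E)-tert-butyldimethyl(prop-1-enyloxy)silane
Conditions: [Ir(cod)(PMePh2)2]PF6 (1 mol %, activated with H2), THF, rt
Reagents that add atoms: none
Why: Iridium-hydride-catalysed allyl ether to enol ether isomerisation should give the E silyl enol ether, which fixes CH3 and OSi trans on the later cyclopropane.

Step 2
Reactants: 2 (E)-tert-butyldimethyl(prop-1-enyloxy)silane; 3 ethyl diazoacetate
Product: 4 ethyl (1R,2R,3S)-2-(tert-butyldimethylsilyloxy)-3-methylcyclopropane-1-carboxylate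
Conditions: CuOTf (1 mol %, from (CuOTf)2·C6H6), (S,S)-tBu-box (1.2 mol %), slow addition of 3, CH2Cl2, 0 °C to rt
Reagents that add atoms: none
Why: Copper–bis(oxazoline) carbenoid cyclopropanation of the electron-rich enol ether is stereospecific for the alkene (CH3 and OTBS stay trans), should place the ester anti to the bulky silyloxy group, and the ligand (enantiomer chosen by analogy with the styrene case, antipode if the sense proves opposite) sets the absolute configuration of all three ring carbons.

Step 3
Reactants: 4 ethyl (1R,2R,3S)-2-(tert-butyldimethylsilyloxy)-3-methylcyclopropane-1-carboxylate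
Product: 5 (1R,2R,3S)-2-(tert-butyldimethylsilyloxy)-3-methylcyclopropane-1-carbaldehyde
Conditions: DIBAL-H (1.05 equiv), CH2Cl2, −78 °C; aqueous Rochelle salt
Reagents that add atoms: none
Why: DIBAL partial reduction stops at the aluminium hemiacetal at −78 °C, no stereocentre is touched, and the intact silyl ether keeps the donor–acceptor cyclopropane closed.

Step 4
Reactants: 5 (1R,2R,3S)-2-(tert-butyldimethylsilyloxy)-3-methylcyclopropane-1-carbaldehyde; 6 (2-carboxyethyl)triphenylphosphonium bromide
Product: 8 (Z)-4-[(1R,2R,3S)-2-(tert-butyldimethylsilyloxy)-3-methylcyclopropyl]but-3-enoic acid, via carboxylate ylide 7 (not isolated)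
Conditions: 6 (1.3 equiv), NaHMDS (2.6 equiv), THF, 0 °C, then 5 at −78 °C to rt; pH 4 work-up
Reagents that add atoms: none
Why: Wittig olefination with the non-stabilised carboxylate ylide is Z-selective, which gives the Z alkenyl group that the cycloaddition needs for the C7/C10 relationship.

Step 5
Reactants: 8 (Z)-4-[(1R,2R,3S)-2-(tert-butyldimethylsilyloxy)-3-methylcyclopropyl]but-3-enoic acid
Product: 9 tert-butyl (Z)-4-[(1R,2R,3S)-2-(tert-butyldimethylsilyloxy)-3-methylcyclopropyl]but-3-enoate
Conditions: tert-butyl 2,2,2-trichloroacetimidate (2 equiv), cyclohexane/CH2Cl2, rt, no added acid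
Reagents that add atoms: tert-butyl 2,2,2-trichloroacetimidate, CC(C)(C)OC(=N)C(Cl)(Cl)Cl
Why: Imidate esterification, in which the carboxylic acid itself activates the imidate, makes the tert-butyl ester without base, so the β,γ-alkene should not move into conjugation.

Step 6
Reactants: 9 tert-butyl (Z)-4-[(1R,2R,3S)-2-(tert-butyldimethylsilyloxy)-3-methylcyclopropyl]but-3-enoate; 10 2-ethynyl-4,4,5,5-tetramethyl-1,3,2-dioxaborolane
Product: 11 cyclohepta-5,8-diene (route numbering) with C7 CH2CO2tBu (α), C9 Bpin, C10 CH3 (α), C1 OTBS (β)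
Conditions: [Rh(CO)2Cl]2 (5 mol %), 10 (2 equiv, slow addition), ClCH2CH2Cl, 80 °C
Reagents that add atoms: none
Why: Monovalent rhodium binds the Z alkene of 9 and inserts into the adjacent C5–C10 cyclopropane bond to give a σ-alkyl/π-allyl rhodacyclohexene, alkyne 10 inserts into the Rh–C7 allyl bond with its unsubstituted carbon (forming C7–C8), and C(sp2)–C(sp3) reductive elimination forms C9–C10 and frees the catalyst. The closest known reaction type is the rhodium-catalysed intermolecular [5+2] cycloaddition of vinylcyclopropanes with alkynes. The seven-membered carbocycle is closed as a formal (5+2) cycloaddition, the ring-closing bond C9–C10 arising by reductive elimination from the eight-membered rhodacycle, with C5=C6 left as the ring alkene. C7 is the only new stereocentre and is fixed relative to C10 by the stereospecific suprafacial course: C10 reacts with retention, and its methyl group (cis to the alkenyl group, turning outward in the rhodacycle) should end up cis to the Z substituent of the alkene, so C7–CH2CO2tBu and C10–CH3 are both α while the C1 silyloxy centre is carried through untouched. Two selectivities are needed: cleavage of C5–C10 and not C5–C1, expected because the cis methyl turns outward whereas the trans silyloxy group on C1 would have to turn inward (and an oxygen substituent weakens the distal ring bond, not the vicinal ones); and the alkyne orientation with boron on C9, expected because the bulky Bpin group stays away from the first-formed C7–C8 bond.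

Step 7
Reactants: 11 cycloheptadienyl boronate
Product: 13 C9 ketone (C8 now CH2; C7 chain α, C10 CH3 α, C1 OTBS β, C5=C6), via C9 enol 12 (not isolated)
Conditions: H2O2 (30 %), NaHCO3, THF/H2O, 0 °C
Reagents that add atoms: hydrogen peroxide, OO
Why: Oxidation of the alkenyl boronate (1,2-shift from boron to oxygen) gives the enol, which tautomerises to the C9 ketone, and the near-neutral conditions should leave C10 unepimerised.

Step 8
Reactants: 13 C9 ketone with C1 OTBS
Product: 14 β-hydroxy ketone (C1 OH β, C9 ketone)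
Conditions: HF·pyridine, pyridine/THF, 0 °C
Reagents that add atoms: none
Why: Fluoride cleavage of the secondary silyl ether under buffered acidic conditions avoids retro-aldol opening of the β-hydroxy ketone.

Step 9
Reactants: 14 β-hydroxy ketone
Product: 15 syn-1,3-diol (C9 OH β, C1 OH β, C10 CH3 α)
Conditions: Et2BOMe, NaBH4, THF/MeOH (4:1), −78 °C; MeOH co-evaporation
Reagents that add atoms: none
Why: Narasaka–Prasad reduction, in which external hydride attacks the boron chelate of the β-hydroxy ketone, gives the syn-1,3-diol, so the C1 hydroxyl (β) sets C9–OH β.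

Step 10
Reactants: 15 syn-1,3-diol
Product: 16 hydroxy enone (C1 ketone conjugated to C5=C6, C9 OH β)
Conditions: MnO2 (20 equiv), CH2Cl2, rt
Reagents that add atoms: none
Why: MnO2 oxidises only the allylic C1 alcohol, leaving the saturated C9 alcohol.

Step 11
Reactants: 16 hydroxy enone
Product: 17 silyl enone (C9 OTBS β)
Conditions: TBSOTf, 2,6-lutidine, CH2Cl2, −78 °C
Reagents that add atoms: tert-butyldimethylsilyl triflate, CC(C)(C)[Si](C)(C)OS(=O)(=O)C(F)(F)F
Why: Silylation blocks C9–OH so that the later acylation can only occur at C5.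

Step 12
Reactants: 17 silyl enone
Product: 18 5β,6β-epoxy ketone
Conditions: t-BuOOH (anhydrous, in decane), DBU, CH2Cl2, 0 °C
Reagents that add atoms: tert-butyl hydroperoxide, CC(C)(C)OO
Why: Weitz–Scheffer nucleophilic epoxidation, in which the peroxide anion adds to C6 anti to the C7 side chain, should place the epoxide on the β face and so set C5 and C6.

Step 13
Reactants: 18 5β,6β-epoxy ketone
Product: 20 keto lactone (6α,12-lactone, C5 OH β, C1 ketone, C9 OTBS β), via epoxy acid 19 (not isolated)
Conditions: CF3CO2H/CH2Cl2 (1:4), 0 °C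
Reagents that add atoms: none
Why: Acidolysis of the tert-butyl ester followed by 5-exo opening of the protonated epoxide at C6 (the carbon remote from the ketone) with inversion gives the cis-fused γ-lactone (C6–O α) and leaves C5–OH β.

Step 14
Reactants: 21 1-methoxybut-2-yne
Product: 22 1-methoxybuta-1,2-diene
Conditions: KOtBu (0.1 equiv), DMSO, rt; distillation
Reagents that add atoms: none
Why: Base-catalysed propargyl-to-allenyl ether isomerisation (prototropic shift) gives the alkoxyallene that serves as a but-2-enoyl anion equivalent.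

Step 15
Reactants: 20 keto lactone; 22 1-methoxybuta-1,2-diene
Product: 24 C1 adduct (C1 OH α, C1 1-methoxybuta-1,2-dien-1-yl β; allene epimers), via lithiated allene 23 (not isolated)
Conditions: 22 (3.5 equiv), n-BuLi (3.3 equiv), THF, −40 °C; CeCl3 (3.5 equiv), −78 °C; then 20; aqueous NaHCO3
Reagents that add atoms: none
Why: 1,2-Addition of the α-metalated alkoxyallene as its organocerium reagent (ketone faster than lactone); chelation of the C5 alkoxide to the carbonyl should turn the C10 methyl pseudo-axial on the α face, so the nucleophile enters from the β face and C1–OH becomes α.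

Step 16
Reactants: 24 C1 adduct
Product: 25 C11 hydroxymethyl lactone (C11 epimers)
Conditions: LDA (3.3 equiv), THF, −78 °C; CH2O (gas), −78 to −20 °C; pH 7 buffer
Reagents that add atoms: formaldehyde, C=O
Why: Aldol reaction of the lactone enolate with formaldehyde (the two hydroxyls are deprotonated first) introduces C13; the C11 configuration is lost in the next step.

Step 17
Reactants: 25 C11 hydroxymethyl lactone
Product: 27 α-methylene lactone (C5 OH β, C1 OH α, C9 OTBS β), via primary mesylate 26 (not isolated)
Conditions: MsCl (1.1 equiv), Et3N, CH2Cl2, −20 °C; then DBU, rt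
Reagents that add atoms: none
Why: Selective mesylation of the primary alcohol and E1cB elimination give the C11=C13 methylene.

Step 18
Reactants: 27 α-methylene lactone; 28 (S)-2-methylbutanoic acid
Product: 29 C5 (S)-2-methylbutanoate
Conditions: 28 (1.5 equiv), DCC, DMAP (0.2 equiv), CH2Cl2, 0 °C to rt
Reagents that add atoms: none
Why: Steglich esterification acylates the only secondary alcohol (C5; C1–OH is tertiary and C9 is silylated), and the acid stereocentre comes in unchanged from 28.

Step 19
Reactants: 29 C5 (S)-2-methylbutanoate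
Product: 31 target CNP0331957.1, via silyl-protected enone 30 (not isolated)
Conditions: HF (48 % aq.)/MeCN, 0 °C to rt
Reagents that add atoms: water, O
Why: Acid hydrolysis of the allenyl enol ether (protonation at the central allene carbon, then hydration) should give the E enone, and the same reagent removes the C9 silyl ether.

**Compound list**

1 | allyl tert-butyldimethylsilyl ether | C=CCO[Si](C)(C)C(C)(C)C | starting material
2 | (E)-tert-butyldimethyl(prop-1-enyloxy)silane | C/C=C/O[Si](C)(C)C(C)(C)C | intermediate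
3 | ethyl diazoacetate | CCOC(=O)C=[N+]=[N-] | starting material
4 | ethyl (1R,2R,3S)-2-(tert-butyldimethylsilyloxy)-3-methylcyclopropane-1-carboxylate (ester trans to OTBS, cis to CH3) | CCOC(=O)[C@H]1[C@H](O[Si](C)(C)C(C)(C)C)[C@H]1C | intermediate
5 | (1R,2R,3S)-2-(tert-butyldimethylsilyloxy)-3-methylcyclopropane-1-carbaldehyde | O=C[C@H]1[C@H](O[Si](C)(C)C(C)(C)C)[C@H]1C | intermediate
6 | (2-carboxyethyl)triphenylphosphonium bromide | OC(=O)CC[P+](c1ccccc1)(c1ccccc1)c1ccccc1.[Br-] | starting material
7 | sodium 3-(triphenylphosphoranylidene)propanoate (carboxylate ylide, not isolated) | [Na+].[O-]C(=O)CC=P(c1ccccc1)(c1ccccc1)c1ccccc1 | intermediate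
8 | (Z)-4-[(1R,2R,3S)-2-(tert-butyldimethylsilyloxy)-3-methylcyclopropyl]but-3-enoic acid | OC(=O)C/C=C\[C@H]1[C@H](O[Si](C)(C)C(C)(C)C)[C@H]1C | intermediate
9 | tert-butyl (Z)-4-[(1R,2R,3S)-2-(tert-butyldimethylsilyloxy)-3-methylcyclopropyl]but-3-enoate | CC(C)(C)OC(=O)C/C=C\[C@H]1[C@H](O[Si](C)(C)C(C)(C)C)[C@H]1C | intermediate
10 | 2-ethynyl-4,4,5,5-tetramethyl-1,3,2-dioxaborolane | C#CB1OC(C)(C)C(C)(C)O1 | starting material
11 | cycloadduct: cyclohepta-5,8-diene with C7 CH2CO2tBu (α), C9 Bpin, C10 CH3 (α), C1 OTBS (β) | CC(C)(C)OC(=O)C[C@@H]1C=C(B2OC(C)(C)C(C)(C)O2)[C@H](C)[C@@H](O[Si](C)(C)C(C)(C)C)C=C1 | intermediate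
12 | C9 enol of 13 (not isolated) | CC(C)(C)OC(=O)C[C@@H]1C=C(O)[C@H](C)[C@@H](O[Si](C)(C)C(C)(C)C)C=C1 | intermediate
13 | C9 ketone: C7 chain α, C10 CH3 α, C1 OTBS β, C5=C6 | CC(C)(C)OC(=O)C[C@@H]1CC(=O)[C@H](C)[C@@H](O[Si](C)(C)C(C)(C)C)C=C1 | intermediate
14 | β-hydroxy ketone: C1 OH β, C9 ketone | CC(C)(C)OC(=O)C[C@@H]1CC(=O)[C@H](C)[C@@H](O)C=C1 | intermediate
15 | syn-1,3-diol: C9 OH β, C1 OH β | CC(C)(C)OC(=O)C[C@@H]1C[C@@H](O)[C@H](C)[C@@H](O)C=C1 | intermediate
16 | hydroxy enone: C1 ketone, C5=C6, C9 OH β | CC(C)(C)OC(=O)C[C@@H]1C[C@@H](O)[C@H](C)C(=O)C=C1 | intermediate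
17 | silyl enone: C9 OTBS β | CC(C)(C)OC(=O)C[C@@H]1C[C@@H](O[Si](C)(C)C(C)(C)C)[C@H](C)C(=O)C=C1 | intermediate
18 | 5β,6β-epoxy ketone | CC(C)(C)OC(=O)C[C@@H]1C[C@@H](O[Si](C)(C)C(C)(C)C)[C@H](C)C(=O)[C@H]2O[C@@H]12 | intermediate
19 | epoxy acid (not isolated) | OC(=O)C[C@@H]1C[C@@H](O[Si](C)(C)C(C)(C)C)[C@H](C)C(=O)[C@H]2O[C@@H]12 | intermediate
20 | keto lactone: 6α,12-lactone, C5 OH β, C1 ketone, C9 OTBS β | O=C1C[C@@H]2C[C@@H](O[Si](C)(C)C(C)(C)C)[C@H](C)C(=O)[C@@H](O)[C@@H]2O1 | intermediate
21 | 1-methoxybut-2-yne | CC#CCOC | starting material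
22 | 1-methoxybuta-1,2-diene (racemic) | CC=C=COC | intermediate
23 | 1-lithio-1-methoxybuta-1,2-diene (not isolated) | [Li]C(OC)=C=CC | intermediate
24 | C1 adduct: C1 OH α, C1 1-methoxybuta-1,2-dien-1-yl β (allene epimers) | O=C1C[C@@H]2C[C@@H](O[Si](C)(C)C(C)(C)C)[C@H](C)[C@@](O)(C(OC)=C=CC)[C@@H](O)[C@@H]2O1 | intermediate
25 | C11 hydroxymethyl lactone (C11 epimers) | O=C1C(CO)[C@@H]2C[C@@H](O[Si](C)(C)C(C)(C)C)[C@H](C)[C@@](O)(C(OC)=C=CC)[C@@H](O)[C@@H]2O1 | intermediate
26 | primary mesylate of 25 (not isolated) | O=C1C(COS(C)(=O)=O)[C@@H]2C[C@@H](O[Si](C)(C)C(C)(C)C)[C@H](C)[C@@](O)(C(OC)=C=CC)[C@@H](O)[C@@H]2O1 | intermediate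
27 | α-methylene lactone: C5 OH β, C1 OH α, C9 OTBS β | C=C1C(=O)O[C@@H]2[C@H]1C[C@@H](O[Si](C)(C)C(C)(C)C)[C@H](C)[C@@](O)(C(OC)=C=CC)[C@H]2O | intermediate
28 | (S)-2-methylbutanoic acid | CC[C@H](C)C(=O)O | starting material
29 | C5 (S)-2-methylbutanoate of 27 | C=C1C(=O)O[C@@H]2[C@H]1C[C@@H](O[Si](C)(C)C(C)(C)C)[C@H](C)[C@@](O)(C(OC)=C=CC)[C@H]2OC(=O)[C@@H](C)CC | intermediate
30 | 9-O-TBS ether of the target (not isolated in step 19) | C=C1C(=O)O[C@@H]2[C@H]1C[C@@H](O[Si](C)(C)C(C)(C)C)[C@H](C)[C@@](O)(C(=O)/C=C/C)[C@H]2OC(=O)[C@@H](C)CC | intermediate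
31 | target CNP0331957.1: (1S,5S,6R,7S,9R,10S) 6α,12-lactone with C11=C13, 1α-OH, 1β-(E)-but-2-enoyl, 5β-(S)-2-methylbutanoyloxy, 9β-OH, 10α-CH3 | C=C1C(=O)O[C@@H]2[C@H]1C[C@@H](O)[C@H](C)[C@@](O)(C(=O)/C=C/C)[C@H]2OC(=O)[C@@H](C)CC | target

**Step count and risks**

Total steps: 19. Longest linear sequence: 18 (steps 1–13 and 15–19; step 14 is a side branch).

Most likely to fail:

1. Step 6. The cycloaddition may stall because allylic strain between the Z substituent and C1 disfavours the reactive rotamer, rhodium may insert into the C5–C1 bond instead of C5–C10, or the alkyne may insert with boron next to C7. The fallback abandons the cycloaddition and closes the ring by olefin metathesis. It sets out from none of the numbered intermediates (it replaces steps 1–8 and starts from purchasable tert-butyl but-3-enoate, pent-1-en-3-one and acrolein) and comes back at compound 14. Cross-metathesis of tert-butyl but-3-enoate with pent-1-en-3-one (second-generation Hoveyda–Grubbs catalyst) should give tert-butyl (E)-5-oxohept-3-enoate F1. Conjugate addition of potassium vinyltrifluoroborate with [Rh(cod)Cl]2 and the BINAP enantiomer that delivers the S centre then sets C7 in tert-butyl (3S)-3-ethenyl-5-oxoheptanoate F2. A Z-enolate syn-aldol reaction with acrolein (Bu2BOTf, iPr2NEt) gives the syn-aldol diene F3; its C10/C1 diastereomer relative to C7 has to be separated. Ring-closing metathesis (second-generation Grubbs catalyst) then gives 14.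

2. Step 15. The organocerium reagent may attack from the α face (anti to the C5 oxygen) instead of the chelation-controlled β face, or attack the lactone. The fallback introduces the C1 oxygen last, from the α face, so it profits from the bias that would defeat step 15. It sets out from compound 20 and comes back at compound 30, which step 19 converts to 31. Wittig reaction of 20 with (methoxymethyl)triphenylphosphonium chloride/KHMDS gives the exocyclic enol ether F6. The lactone is hydroxymethylated as in step 16 to F7, mesylated to F8 and eliminated as in step 17 to the methylene lactone F9, which is acylated with 28 as in step 18 to the ester F10. Dimethyldioxirane epoxidation of the enol ether anti to the allylic C5 acyloxy group, then aqueous work-up, should give the α-hydroxy aldehyde F11. Nozaki–Hiyama–Kishi addition of (E)-1-iodoprop-1-ene (CrCl2, catalytic NiCl2, DMF) gives the allylic diol F12, and MnO2 oxidation of its secondary allylic alcohol gives 30.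

3. Step 2. Carbene transfer to a 1,2-disubstituted silyl enol ether may show low enantioselectivity or poor ester/OTBS diastereoselectivity. The fallback replaces catalyst control by a covalently bound auxiliary and physical separation. It sets out from compound 2 and comes back at compound 5. Cyclopropanation of 2 with (1R,2S,5R)-menthyl diazoacetate F4 (same copper catalyst, matched pair) gives the menthyl ester F5, which is separated from its diastereomers by chromatography or crystallisation. DIBAL-H reduction at −78 °C then gives 5.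

**Further compounds**

F1 | step 6 | tert-butyl (E)-5-oxohept-3-enoate | CCC(=O)/C=C/CC(=O)OC(C)(C)C
F2 | step 6 | tert-butyl (3S)-3-ethenyl-5-oxoheptanoate | CC(C)(C)OC(=O)C[C@@H](C=C)CC(=O)CC
F3 | step 6 | syn-aldol diene (tert-butyl 3-ethenyl-7-hydroxy-6-methyl-5-oxonon-8-enoate; C7 chain, C10 CH3 and C1 OH as in 14) | CC(C)(C)OC(=O)C[C@@H](C=C)CC(=O)[C@H](C)[C@@H](O)C=C
F4 | step 2 | (1R,2S,5R)-menthyl diazoacetate | CC(C)[C@@H]1CC[C@@H](C)C[C@H]1OC(=O)C=[N+]=[N-]
F5 | step 2 | (1R,2S,5R)-menthyl (1R,2R,3S)-2-(tert-butyldimethylsilyloxy)-3-methylcyclopropane-1-carboxylate | CC(C)[C@@H]1CC[C@@H](C)C[C@H]1OC(=O)[C@H]1[C@H](O[Si](C)(C)C(C)(C)C)[C@H]1C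
F6 | step 15 | exocyclic enol ether (C1=CH–OMe) of keto lactone 20 | O=C1C[C@@H]2C[C@@H](O[Si](C)(C)C(C)(C)C)[C@H](C)C(=COC)[C@@H](O)[C@@H]2O1
F7 | step 15 | C11 hydroxymethyl lactone of F6 | O=C1C(CO)[C@@H]2C[C@@H](O[Si](C)(C)C(C)(C)C)[C@H](C)C(=COC)[C@@H](O)[C@@H]2O1
F8 | step 15 | primary mesylate of F7 | O=C1C(COS(C)(=O)=O)[C@@H]2C[C@@H](O[Si](C)(C)C(C)(C)C)[C@H](C)C(=COC)[C@@H](O)[C@@H]2O1
F9 | step 15 | α-methylene lactone with C1 enol ether | C=C1C(=O)O[C@@H]2[C@H]1C[C@@H](O[Si](C)(C)C(C)(C)C)[C@H](C)C(=COC)[C@H]2O
F10 | step 15 | C5 (S)-2-methylbutanoate of F9 | C=C1C(=O)O[C@@H]2[C@H]1C[C@@H](O[Si](C)(C)C(C)(C)C)[C@H](C)C(=COC)[C@H]2OC(=O)[C@@H](C)CC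
F11 | step 15 | α-hydroxy aldehyde (C1 OH α, C1 CHO β) | C=C1C(=O)O[C@@H]2[C@H]1C[C@@H](O[Si](C)(C)C(C)(C)C)[C@H](C)[C@@](O)(C=O)[C@H]2OC(=O)[C@@H](C)CC
F12 | step 15 | allylic diol (C2 carbinol epimers) | C=C1C(=O)O[C@@H]2[C@H]1C[C@@H](O[Si](C)(C)C(C)(C)C)[C@H](C)[C@@](O)(C(O)/C=C/C)[C@H]2OC(=O)[C@@H](C)CC
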